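**Plan**
Labels: C1 angular-methyl quaternary carbon, C4 isopropyl carbinol, C5 ring-fusion CH, C6 ester carbon, C8–C9 epoxide; ring A = C1–C5, ring B = C5–C10 plus C1. With the C6 oxygen read as a C5=C6 enol and the epoxide as a C8=C9 alkene, ring B is a cyclohepta-1,4-diene around quaternary C1.
Retrosynthesis: cut the C6–O acyl bond, then the two epoxide C–O bonds, take the C8 methyl back to an ester, and cut ring B at C7–C8 and C1–C10 into a 2-silyloxydiene on ring A and methyl 2-diazobut-3-enoate.
Forward: ring A is made first from (S)-terpinen-4-ol by ozonolysis and aldol ring contraction; ring B closes in one operation by vinylcarbenoid cyclopropanation of C6=C7 followed by Cope rearrangement; ester-to-methyl reduction, ketone unmasking, C6 reduction, epoxidation and veratroylation follow.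
Stereochemistry: C4 from terpinen-4-ol; C1 from the catalyst-controlled cyclopropanation, relayed through the boat Cope transition state; C5 by protonation to the trans-fused ketone; C6 by hydride delivered from the C4 hydroxyl; C8/C9 by epoxidation directed by the C6 hydroxyl.

Key step: step 10

Remark: β denotes the face of the bicycle that carries the C1 methyl group and α the opposite face; (S)-(+)-terpinen-4-ol is taken as available in high enantiomeric purity.

**Route**

Step 1
Reactants: 1 (S)-(+)-terpinen-4-ol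
Product: 2 triethyl{[(1S)-4-methyl-1-(propan-2-yl)cyclohex-3-en-1-yl]oxy}silane
Conditions: TESOTf, 2,6-lutidine, CH2Cl2, −78 → 0 °C
Reagents that add atoms: triethylsilyl triflate, CC[Si](CC)(CC)OS(=O)(=O)C(F)(F)F
Why: Silylation of a hindered tertiary alcohol with a silyl triflate under lutidine buffering should proceed cleanly and leaves the C4 stereocentre untouched.

Step 2
Reactants: 2 triethyl{[(1S)-4-methyl-1-(propan-2-yl)cyclohex-3-en-1-yl]oxy}silane
Product: 4 (3S)-6-oxo-3-(propan-2-yl)-3-[(triethylsilyl)oxy]heptanal, via ozonide 3 (not isolated)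
Conditions: O3, CH2Cl2, −78 °C; then PPh3, −78 °C → rt
Reagents that add atoms: ozone, [O-][O+]=O
Why: Ozonolysis with reductive work-up cleaves the only alkene to the 1,6-keto aldehyde, and the silyl ether is inert to ozone and phosphine.

Step 3
Reactants: 4 (3S)-6-oxo-3-(propan-2-yl)-3-[(triethylsilyl)oxy]heptanal
Product: 5 (5R)-2-methyl-5-(propan-2-yl)-5-[(triethylsilyl)oxy]cyclopent-1-ene-1-carbaldehyde
Conditions: piperidine, AcOH, PhH, rt → 60 °C
Reagents that add atoms: none
Why: Amine-mediated intramolecular aldol condensation, in which the enamine of the aldehyde attacks the methyl ketone and dehydration gives the formylcyclopentene, is the classical ring contraction of 1,6-keto aldehydes and fixes the regiochemistry because the aldehyde is the nucleophile.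

Step 4
Reactants: 5 (5R)-2-methyl-5-(propan-2-yl)-5-[(triethylsilyl)oxy]cyclopent-1-ene-1-carbaldehyde
Product: 6 1-[(5R)-2-methyl-5-(propan-2-yl)-5-[(triethylsilyl)oxy]cyclopent-1-en-1-yl]ethan-1-ol (both carbinol epimers)
Conditions: MeMgBr, THF, −78 → 0 °C
Reagents that add atoms: methylmagnesium bromide, C[Mg]Br
Why: Grignard 1,2-addition to the hindered β,β-disubstituted enal should be clean, and the new carbinol centre is irrelevant because it is oxidised in the next step.

Step 5
Reactants: 6 1-[(5R)-2-methyl-5-(propan-2-yl)-5-[(triethylsilyl)oxy]cyclopent-1-en-1-yl]ethan-1-ol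
Product: 7 1-[(5R)-2-methyl-5-(propan-2-yl)-5-[(triethylsilyl)oxy]cyclopent-1-en-1-yl]ethan-1-one
Conditions: Dess–Martin periodinane, NaHCO3, CH2Cl2, 0 °C → rt
Reagents that add atoms: none
Why: Dess–Martin oxidation of a secondary allylic alcohol under buffered conditions spares the tertiary silyl ether.

Step 6
Reactants: 7 1-[(5R)-2-methyl-5-(propan-2-yl)-5-[(triethylsilyl)oxy]cyclopent-1-en-1-yl]ethan-1-one
Product: 8 tert-butyldimethyl({1-[(5R)-2-methyl-5-(propan-2-yl)-5-[(triethylsilyl)oxy]cyclopent-1-en-1-yl]ethenyl}oxy)silane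
Conditions: TBSOTf, Et3N, CH2Cl2, −78 → 0 °C
Reagents that add atoms: tert-butyldimethylsilyl triflate, CC(C)(C)[Si](C)(C)OS(=O)(=O)C(F)(F)F
Why: Soft enolisation with silyl triflate and amine removes a proton from the acetyl methyl group and gives the cross-conjugated 2-silyloxydiene, the usual outcome for acetylcycloalkenes.

Step 7
Reactants: 9 methyl acetoacetate
Product: 10 methyl 2-diazo-3-oxobutanoate
Conditions: p-ABSA, Et3N, MeCN, 0 °C → rt
Reagents that add atoms: 4-acetamidobenzenesulfonyl azide, CC(=O)Nc1ccc(cc1)S(=O)(=O)N=[N+]=[N-]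
Why: Regitz diazo transfer to the activated methylene of a β-keto ester is standard.

Step 8
Reactants: 10 methyl 2-diazo-3-oxobutanoate
Product: 11 methyl 2-diazo-3-hydroxybutanoate (racemic)
Conditions: NaBH4, MeOH, 0 °C
Reagents that add atoms: none
Why: Borohydride reduces the ketone and leaves the diazo ester intact, the known first stage of the vinyldiazoacetate preparation.

Step 9
Reactants: 11 methyl 2-diazo-3-hydroxybutanoate
Product: 12 methyl 2-diazobut-3-enoate
Conditions: POCl3, Et3N, CH2Cl2, 0 °C; used at once as a hexane solution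
Reagents that add atoms: none
Why: Dehydration of the β-hydroxy α-diazo ester through its dichlorophosphate (E1cB-type elimination) gives the vinyldiazoacetate, which is used immediately because it cyclises to a pyrazole on standing.

Step 10
Reactants: 8 tert-butyldimethyl({1-[(5R)-2-methyl-5-(propan-2-yl)-5-[(triethylsilyl)oxy]cyclopent-1-en-1-yl]ethenyl}oxy)silane; 12 methyl 2-diazobut-3-enoate
Product: 14 methyl (3R,8aR)-4-[(tert-butyldimethylsilyl)oxy]-8a-methyl-3-(propan-2-yl)-3-[(triethylsilyl)oxy]-1,2,3,5,8,8a-hexahydroazulene-6-carboxylate, via divinylcyclopropane 13 (not isolated)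
Conditions: Rh2(S-DOSP)4 (1 mol%), hexanes, −40 °C → rt, slow addition of 12 (3 equiv); then PhMe, 80 °C
Reagents that add atoms: none
Why: Rh2(S-DOSP)4, a tetraprolinate of divalent rhodium, turns 12 into a donor/acceptor vinylcarbenoid that cyclopropanates the electron-rich, unhindered C6=C7 enol ether of 8 (bonds C7–C8 and C6–C8), and the cis-divinylcyclopropane 13 then undergoes a strain-releasing Cope rearrangement through a boat transition state that breaks C6–C8 and forms C1–C10. The closest known reaction type is the tandem cyclopropanation/divinylcyclopropane rearrangement (formal (4+3) cycloaddition) of vinyldiazoacetates with dienes, which is known for 2-silyloxydienes and for diene termini that become quaternary. Ring B closes in the [3,3] shift as a cyclohepta-1,4-diene carrying the C5=C6 silyl enol ether and the C8=C9 enoate. C1 is the only new stereocentre of 14 and is controlled by the (1S,2R) configuration of 13, which the catalyst sets and the boat geometry transfers by forcing C10 onto one face of C1; the S catalyst is chosen because the R catalyst gives the opposite spatial sense in the established cyclopropanations of styrene-type alkenes. The step needs attack at C6=C7 rather than the tetrasubstituted C5=C1 (sterics and electronics), carbenoid rather than vinylogous reactivity (hydrocarbon solvent, electron-rich prolinate ligands), a cis-divinyl arrangement and a single enantioface (catalyst), and warming is included because the cis methyl group at C1 slows the rearrangement.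

Step 11
Reactants: 14 methyl (3R,8aR)-4-[(tert-butyldimethylsilyl)oxy]-8a-methyl-3-(propan-2-yl)-3-[(triethylsilyl)oxy]-1,2,3,5,8,8a-hexahydroazulene-6-carboxylate
Product: 15 [(3R,8aR)-4-[(tert-butyldimethylsilyl)oxy]-8a-methyl-3-(propan-2-yl)-3-[(triethylsilyl)oxy]-1,2,3,5,8,8a-hexahydroazulen-6-yl]methanol
Conditions: i-Bu2AlH, CH2Cl2, −78 °C; aq. KNaC4H4O6
Reagents that add atoms: none
Why: 1,2-Reduction of the α,β-unsaturated ester by i-Bu2AlH at low temperature gives the allylic alcohol, and the silyl ether and silyl enol ether are inert.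

Step 12
Reactants: 15 [(3R,8aR)-4-[(tert-butyldimethylsilyl)oxy]-8a-methyl-3-(propan-2-yl)-3-[(triethylsilyl)oxy]-1,2,3,5,8,8a-hexahydroazulen-6-yl]methanol
Product: 17 tert-butyl{[(3R,8aR)-6,8a-dimethyl-3-(propan-2-yl)-3-[(triethylsilyl)oxy]-1,2,3,5,8,8a-hexahydroazulen-4-yl]oxy}dimethylsilane, via pyridinium sulfate 16 (not isolated)
Conditions: SO3·pyridine, THF, 0 °C; then LiAlH4, 0 °C → rt
Reagents that add atoms: none
Why: Deoxygenation of a primary allylic alcohol through its sulfate monoester and hydride displacement (SN2 at the unhindered CH2) is known to proceed without allylic transposition, and the anionic leaving group should not ionise toward the neighbouring enol ether.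

Step 13
Reactants: 17 tert-butyl{[(3R,8aR)-6,8a-dimethyl-3-(propan-2-yl)-3-[(triethylsilyl)oxy]-1,2,3,5,8,8a-hexahydroazulen-4-yl]oxy}dimethylsilane
Product: 19 (3R,3aR,8aR)-3-hydroxy-6,8a-dimethyl-3-(propan-2-yl)-1,2,3,3a,8,8a-hexahydroazulen-4(5H)-one, via TES ketone 18 (not isolated)
Conditions: TBAF, AcOH, THF, −40 → 0 °C; then HF·pyridine, pyridine, 0 °C → rt
Reagents that add atoms: none
Why: Buffered fluoride unmasks the C6 ketone by protodesilylation while the C4 silyl ether is still in place, so C5 should be protonated on the α-face, away from the triethylsilyloxy group and the C1 methyl group, to give the trans-fused ketone, which is also the more stable epimer because C6 then avoids the isopropyl group; HF·pyridine then frees the tertiary alcohol without base, which avoids retro-aldol cleavage and migration of the β,γ-alkene.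

Step 14
Reactants: 19 (3R,3aR,8aR)-3-hydroxy-6,8a-dimethyl-3-(propan-2-yl)-1,2,3,3a,8,8a-hexahydroazulen-4(5H)-one
Product: 20 (3R,3aS,4S,8aR)-6,8a-dimethyl-3-(propan-2-yl)-1,2,3,3a,4,5,8,8a-octahydroazulene-3,4-diol (4β,6α-diol in the labels used here)
Conditions: Me4NBH(OAc)3, MeCN/AcOH, −25 °C
Reagents that add atoms: none
Why: In this Evans–Saksena hydroxyl-directed reduction the alkoxyborohydride formed at the C4 hydroxyl delivers hydride intramolecularly to the β-face of the C6 ketone, which gives the 1,3-anti diol (C6 hydroxyl α) and leaves the isolated alkene alone.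

Step 15
Reactants: 20 (3R,3aS,4S,8aR)-6,8a-dimethyl-3-(propan-2-yl)-1,2,3,3a,4,5,8,8a-octahydroazulene-3,4-diol
Product: 21 8α,9α-epoxide of 20 [(1R,4R,5S,6S,8R,9S)-8,9-epoxy-4,6-diol in the labels used here]
Conditions: VO(acac)2 (cat.), t-BuOOH, CH2Cl2, 0 °C → rt
Reagents that add atoms: tert-butyl hydroperoxide, CC(C)(C)OO
Why: Vanadium-catalysed epoxidation directed by the homoallylic C6 hydroxyl should deliver oxygen to the face of C8=C9 syn to that hydroxyl (α), setting C8 and C9 together.

Step 16
Reactants: 21 8α,9α-epoxide of 20; 22 3,4-dimethoxybenzoyl chloride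
Product: 23 CNP0251065.1, the 6-O-(3,4-dimethoxybenzoyl) ester of 21 [(1R,4R,5S,6S,8R,9S) in the labels used here]
Conditions: Et3N, DMAP (cat.), CH2Cl2, 0 °C → rt
Reagents that add atoms: none
Why: DMAP-catalysed acylation should discriminate the secondary C6 hydroxyl from the tertiary C4 hydroxyl, and the basic medium leaves the epoxide intact.

**Compound list**
1 | (S)-(+)-terpinen-4-ol, (1S)-4-methyl-1-(propan-2-yl)cyclohex-3-en-1-ol | CC1=CC[C@](O)(C(C)C)CC1 | starting material
2 | triethyl{[(1S)-4-methyl-1-(propan-2-yl)cyclohex-3-en-1-yl]oxy}silane | CC1=CC[C@](O[Si](CC)(CC)CC)(C(C)C)CC1 | intermediate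
3 | ozonide of 2, 1-methyl-4-(propan-2-yl)-4-[(triethylsilyl)oxy]-7,8,9-trioxabicyclo[4.2.1]nonane (C4 as in 2, bridgehead diastereomers; not isolated) | CC12CC[C@@](O[Si](CC)(CC)CC)(C(C)C)CC(OO1)O2 | intermediate
4 | (3S)-6-oxo-3-(propan-2-yl)-3-[(triethylsilyl)oxy]heptanal | CC(=O)CC[C@@](CC=O)(O[Si](CC)(CC)CC)C(C)C | intermediate
5 | (5R)-2-methyl-5-(propan-2-yl)-5-[(triethylsilyl)oxy]cyclopent-1-ene-1-carbaldehyde | O=CC1=C(C)CC[C@@]1(O[Si](CC)(CC)CC)C(C)C | intermediate
6 | 1-[(5R)-2-methyl-5-(propan-2-yl)-5-[(triethylsilyl)oxy]cyclopent-1-en-1-yl]ethan-1-ol (both carbinol epimers) | CC(O)C1=C(C)CC[C@@]1(O[Si](CC)(CC)CC)C(C)C | intermediate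
7 | 1-[(5R)-2-methyl-5-(propan-2-yl)-5-[(triethylsilyl)oxy]cyclopent-1-en-1-yl]ethan-1-one | CC(=O)C1=C(C)CC[C@@]1(O[Si](CC)(CC)CC)C(C)C | intermediate
8 | tert-butyldimethyl({1-[(5R)-2-methyl-5-(propan-2-yl)-5-[(triethylsilyl)oxy]cyclopent-1-en-1-yl]ethenyl}oxy)silane | C=C(O[Si](C)(C)C(C)(C)C)C1=C(C)CC[C@@]1(O[Si](CC)(CC)CC)C(C)C | intermediate
9 | methyl acetoacetate (methyl 3-oxobutanoate) | CC(=O)CC(=O)OC | starting material
10 | methyl 2-diazo-3-oxobutanoate | CC(=O)C(=[N+]=[N-])C(=O)OC | intermediate
11 | methyl 2-diazo-3-hydroxybutanoate (racemic) | CC(O)C(=[N+]=[N-])C(=O)OC | intermediate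
12 | methyl 2-diazobut-3-enoate | C=CC(=[N+]=[N-])C(=O)OC | intermediate
13 | methyl (1S,2R)-2-[(tert-butyldimethylsilyl)oxy]-1-ethenyl-2-[(5R)-2-methyl-5-(propan-2-yl)-5-[(triethylsilyl)oxy]cyclopent-1-en-1-yl]cyclopropane-1-carboxylate (not isolated) | COC(=O)[C@]1(C=C)C[C@@]1(O[Si](C)(C)C(C)(C)C)C2=C(C)CC[C@@]2(O[Si](CC)(CC)CC)C(C)C | intermediate
14 | methyl (3R,8aR)-4-[(tert-butyldimethylsilyl)oxy]-8a-methyl-3-(propan-2-yl)-3-[(triethylsilyl)oxy]-1,2,3,5,8,8a-hexahydroazulene-6-carboxylate | CC(C)(C)[Si](C)(C)OC1=C2[C@](O[Si](CC)(CC)CC)(C(C)C)CC[C@]2(C)CC=C(C(=O)OC)C1 | intermediate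
15 | [(3R,8aR)-4-[(tert-butyldimethylsilyl)oxy]-8a-methyl-3-(propan-2-yl)-3-[(triethylsilyl)oxy]-1,2,3,5,8,8a-hexahydroazulen-6-yl]methanol | CC(C)(C)[Si](C)(C)OC1=C2[C@](O[Si](CC)(CC)CC)(C(C)C)CC[C@]2(C)CC=C(CO)C1 | intermediate
16 | pyridinium sulfate monoester of 15 (not isolated) | CC(C)(C)[Si](C)(C)OC1=C2[C@](O[Si](CC)(CC)CC)(C(C)C)CC[C@]2(C)CC=C(COS(=O)(=O)[O-])C1.c1cc[nH+]cc1 | intermediate
17 | tert-butyl{[(3R,8aR)-6,8a-dimethyl-3-(propan-2-yl)-3-[(triethylsilyl)oxy]-1,2,3,5,8,8a-hexahydroazulen-4-yl]oxy}dimethylsilane | CC(C)(C)[Si](C)(C)OC1=C2[C@](O[Si](CC)(CC)CC)(C(C)C)CC[C@]2(C)CC=C(C)C1 | intermediate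
18 | (3R,3aR,8aR)-6,8a-dimethyl-3-(propan-2-yl)-3-[(triethylsilyl)oxy]-1,2,3,3a,8,8a-hexahydroazulen-4(5H)-one (not isolated) | O=C1CC(C)=CC[C@@]2(C)CC[C@@](O[Si](CC)(CC)CC)(C(C)C)[C@H]12 | intermediate
19 | (3R,3aR,8aR)-3-hydroxy-6,8a-dimethyl-3-(propan-2-yl)-1,2,3,3a,8,8a-hexahydroazulen-4(5H)-one | O=C1CC(C)=CC[C@@]2(C)CC[C@@](O)(C(C)C)[C@H]12 | intermediate
20 | (3R,3aS,4S,8aR)-6,8a-dimethyl-3-(propan-2-yl)-1,2,3,3a,4,5,8,8a-octahydroazulene-3,4-diol | O[C@H]1CC(C)=CC[C@@]2(C)CC[C@@](O)(C(C)C)[C@H]12 | intermediate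
21 | 8α,9α-epoxide of 20, (1R,4R,5S,6S,8R,9S)-8,9-epoxy-4,6-diol in the labels used here | O[C@H]1C[C@@]2(C)O[C@H]2C[C@@]2(C)CC[C@@](O)(C(C)C)[C@H]12 | intermediate
22 | 3,4-dimethoxybenzoyl chloride | COc1ccc(C(=O)Cl)cc1OC | starting material
23 | CNP0251065.1, 6-O-(3,4-dimethoxybenzoyl) ester of 21 | COc1ccc(C(=O)O[C@H]2C[C@@]3(C)O[C@H]3C[C@@]3(C)CC[C@@](O)(C(C)C)[C@H]23)cc1OC | target

**Step count and risks**
Total steps: 16. Longest linear sequence: 13 steps (steps 1–6 and 10–16, from 1).

Step 10. The sigmatropic shift may stall at the cyclopropane stage, because C1 is a fully substituted terminus with a cis methyl group. If it is forced, the donor–acceptor cyclopropane may open heterolytically, which would erode the transfer of chirality to C1 or divert closure to a five-membered ring. Fallback, from 13 back to 15: the cyclopropanation is stopped at low temperature, 13 is isolated and its ester is reduced with i-Bu2AlH to [(1R,2S)-2-[(tert-butyldimethylsilyl)oxy]-1-ethenyl-2-[(5R)-2-methyl-5-(propan-2-yl)-5-[(triethylsilyl)oxy]cyclopent-1-en-1-yl]cyclopropyl]methanol F1. Without the acceptor the ring cannot open as a zwitterion, so F1 can be heated in toluene or xylene (110–140 °C) until the concerted Cope rearrangement is complete. This gives allylic alcohol 15 directly and keeps the catalyst-set configuration.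

Step 13. This is the least secure stereochemical step: C5 may be protonated from the β-face under kinetic control and give the cis-fused ketone. Correction on 19 is not possible, because base or acid also moves the C8=C9 alkene into conjugation or triggers retro-aldol cleavage. Fallback, from 17 back to 18:
- 17 is cleaved with K2CO3 in MeOH and left to equilibrate, so that C5 settles in the trans-fused arrangement while the alkene moves into conjugation. The main product should be the conjugated enone (3R,3aR,8aS)-6,8a-dimethyl-3-(propan-2-yl)-3-[(triethylsilyl)oxy]-2,3,3a,7,8,8a-hexahydroazulen-4(1H)-one F2; any non-conjugated trans ketone present is 18 itself. The C4–O bond lies near the enolate plane, which should disfavour β-elimination.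
- TBSOTf/Et3N converts the mixture by γ-deprotonation into the linear silyl dienol ether tert-butyl{[(3R,3aS,8aR)-6,8a-dimethyl-3-(propan-2-yl)-3-[(triethylsilyl)oxy]-1,2,3,3a,8,8a-hexahydroazulen-4-yl]oxy}dimethylsilane F3.
- Buffered TBAF at −78 °C protonates the dienolate at C7 (kinetic α-protonation, the classical deconjugation) and returns 18 with C5 already fixed. 18 then goes on to the HF·pyridine stage of step 13.

Step 15. Oxygen may be delivered to the β-face, or turnover may be slow, because the directing hydroxyl is only homoallylic and sits on a flexible seven-membered ring. Fallback, from 20 back to 21: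
- The secondary hydroxyl of 20 is converted (Boc2O, DMAP) into tert-butyl (3R,3aS,4S,8aR)-3-hydroxy-6,8a-dimethyl-3-(propan-2-yl)-1,2,3,3a,4,5,8,8a-octahydroazulen-4-yl carbonate F4.
- IBr in toluene at −80 °C induces iodocarbonate cyclisation: the carbonate oxygen attacks tertiary C8 from the α-face through a six-membered ring and iodine ends up β on C9, giving the 6α,8α-cyclic carbonate of the 9β-iodo-4β,6α,8α-triol F5.
- K2CO3 in MeOH cleaves the carbonate, and the liberated C8 alkoxide displaces iodide with inversion to give the 8α,9α-epoxide 21.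

**Further compounds**
F1 | step 10 | [(1R,2S)-2-[(tert-butyldimethylsilyl)oxy]-1-ethenyl-2-[(5R)-2-methyl-5-(propan-2-yl)-5-[(triethylsilyl)oxy]cyclopent-1-en-1-yl]cyclopropyl]methanol | OC[C@]1(C=C)C[C@@]1(O[Si](C)(C)C(C)(C)C)C2=C(C)CC[C@@]2(O[Si](CC)(CC)CC)C(C)C
F2 | step 13 | (3R,3aR,8aS)-6,8a-dimethyl-3-(propan-2-yl)-3-[(triethylsilyl)oxy]-2,3,3a,7,8,8a-hexahydroazulen-4(1H)-one | O=C1C=C(C)CC[C@@]2(C)CC[C@@](O[Si](CC)(CC)CC)(C(C)C)[C@H]12
F3 | step 13 | tert-butyl{[(3R,3aS,8aR)-6,8a-dimethyl-3-(propan-2-yl)-3-[(triethylsilyl)oxy]-1,2,3,3a,8,8a-hexahydroazulen-4-yl]oxy}dimethylsilane | CC(C)(C)[Si](C)(C)OC1=CC(C)=CC[C@@]2(C)CC[C@@](O[Si](CC)(CC)CC)(C(C)C)[C@H]12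
F4 | step 15 | tert-butyl (3R,3aS,4S,8aR)-3-hydroxy-6,8a-dimethyl-3-(propan-2-yl)-1,2,3,3a,4,5,8,8a-octahydroazulen-4-yl carbonate | CC(C)(C)OC(=O)O[C@H]1CC(C)=CC[C@@]2(C)CC[C@@](O)(C(C)C)[C@H]12
F5 | step 15 | 6α,8α-cyclic carbonate of the 9β-iodo-4β,6α,8α-triol | O=C1O[C@H]2C[C@@](C)(O1)[C@H](I)C[C@@]3(C)CC[C@@](O)(C(C)C)[C@H]23
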